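How much bis adduct stands in this flask after 20 min, and which charge of reagent leaves most?

| flask | substrate | reagent | remark | time |
|---|---|---|---|---|
| grey | 0.25 M | 1 equiv | the very flask that is asked about, followed so far |  |
| flask | 0.25 M | 1.00 equiv |  | 20 min |

grey run (percent of the substrate charged)

| time / min | bis adduct / % | mono adduct / % |
|---|---|---|
| 1.33 | 6.9 | 34.1 |
| 2.50 | 11.8 | 37.6 |
| 4.00 | 16.2 | 38.6 |
| 5.00 | 18.6 | 38.1 |
| 6.00 | 19.4 | 37.9 |

(each reading ± 0.5 percentage points)

1. equivalents of reagent to substrate, everything else as given, that leave most bis adduct at 20 min
2. the amount of bis adduct then, in percent of the substrate charged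
3. the amount of bis adduct with the amounts as given



A bis adduct holds two reagents and a mono adduct one, so at the last reading of this flask I can account for this part of the reagent charge:

seen reagent = mono adduct + 2 × bis adduct = 76.7%

bis adduct ÷ seen reagent = 25.3%

I call this quotient the bis yield per reagent: bis adducts formed for each reagent spent.

Two extreme versions of this flask can be solved in the head. In the first, the unseen reagent is lost and this flask stops, leaving the last reading of 19.4%. The second starts from the mono adduct readings, which lie between 37.6% and 38.6% from 2.50 min to 6.00 min, a spread of 1 percentage point against a scatter of 0.5 points on each reading. If mono adduct then stands still, the charge outside it sits in pairs: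

(charge − mono adduct) ÷ 2 = 31.1%

I expect this flask between them, with the unseen reagent dividing as the seen part did:

bis adduct = yield × charge = 25.3%

The forecast is lower: 20.5% (range 19.3% to 22.5%), judging that “the flask is essentially finished by 20 min”. For the best charge it gives 97% at 3 equiv.

This flask gives 25.7%, and the most bis adduct is 46.2% at 1.98 equiv.

    substrate + reagent → mono adduct (k = 0.0490 /M/s)
    reagent + mono adduct → bis adduct (k = 0.0220 /M/s)
    reagent + bis adduct → triple product (k = 0.00800 /M/s)
    reagent + triple product → tetra adduct (k = 0.00260 /M/s)
    substrate ⇌ dormant form (K = 1.50, k = 0.00730 /s)

The forecast's figure for this flask is close to the last reading taken over. Reagent, the limiting reagent, is down to 0.42% of its charge at 20.0 min, and the yield had put bis adduct at 25.3%. On the neighbour flask charged with 1.70 equiv, the same yield times that charge reckons 43.0%. That neighbour flask gives 44.3% of bis adduct, beside 16.7% of triple product.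

The numbers in the tables were generated by integration for an exercise, and the scatter is random.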